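Each 2,4-dihydroxybenzoyl ring (atoms C1′–C6′, C1′ on the ketone) is cut at C1′–C2′ and C5′–C6′: C1′ and C6′ are the two alkyne carbons of an ethynyl ketone, C2′–C5′ the backbone of a 1,1-dimethoxy-3-silyloxybutadiene that already carries the oxygens at C2′ and C4′. The feature exploited is this 1,3-relationship of the ring oxygens, ortho and para to the acyl carbon. A double Diels–Alder/aromatisation on the bis(ethynyl ketone) of the α-truxillic cyclobutane closes both arene rings in one operation, while the four cyclobutane stereocentres come intact from α-truxillic acid. The precursor is the centrosymmetric 1,3-dipropynoyl-2,4-diphenylcyclobutane. Chelation-assisted cleavage of the two ortho methyl ethers then gives the target.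

Key step: step 5

Remark: the target is the achiral, centrosymmetric (1α,2α,3β,4β) isomer (acyl groups trans to each other, phenyl groups trans to each other, each acyl cis to one neighbouring phenyl), so only relative configuration has to be kept; α-truxillic acid of this configuration is taken as purchased.

Step 1
Reactants: 1 α-truxillic acid, (1α,2α,3β,4β)-2,4-diphenylcyclobutane-1,3-dicarboxylic acid
Product: 3 (1α,2α,3β,4β)-N,N'-dimethoxy-N,N'-dimethyl-2,4-diphenylcyclobutane-1,3-dicarboxamide, via α-truxilloyl dichloride 2 (not isolated)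
Conditions: SOCl2, 75 °C; evaporate; MeNH(OMe)·HCl, pyridine, CH2Cl2, 0 °C → rt
Reagents that add atoms: N,O-dimethylhydroxylamine hydrochloride, CNOC.Cl; thionyl chloride, O=S(Cl)Cl (chlorine of 2 only)
Why: Acid chloride formation followed by N-acylation of the hydroxylamine (Weinreb amide synthesis) should proceed without touching the ring carbons, since pyridine is too weak a base to convert 2 into a ketene, so the four stereocentres of 1 are carried over unchanged.

Step 2
Reactants: 3 (1α,2α,3β,4β)-N,N'-dimethoxy-N,N'-dimethyl-2,4-diphenylcyclobutane-1,3-dicarboxamide; 4 ethynylmagnesium bromide (two equivalents react)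
Product: 6 (1α,2α,3β,4β)-1,1'-(2,4-diphenylcyclobutane-1,3-diyl)bis(prop-2-yn-1-one), via bis(bromomagnesium hemiaminal) chelate 5 (not isolated)
Conditions: 4 (0.5 M in THF, 5 equiv), THF, 0 °C → rt; cannulate into 1 M HCl, 0 °C
Reagents that add atoms: ethynylmagnesium bromide (4), C#C[Mg]Br
Why: In this Weinreb ketone synthesis each amide takes up one alkynyl Grignard reagent to give a magnesium chelate that cannot over-add and collapses to the ketone only on the inverse quench into cold acid, which protonates the released N,O-dimethylhydroxylamine before it can add to the ynone; no stereocentre of the product is formed or disturbed.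

Step 3
Reactants: 7 1,1-dimethoxyethene (two equivalents); 8 acetyl chloride
Product: 9 4,4-dimethoxybut-3-en-2-one
Conditions: 7 (2.1 equiv), Et2O, 0 °C → rt; distil
Reagents that add atoms: acetyl chloride (8), CC(=O)Cl
Why: C-Acylation of the electron-rich ketene acetal by the acid chloride gives a dimethoxycarbenium ion that loses the proton of its doubly activated CH2 group, the second equivalent of 7 taking up the HCl as methyl acetate and chloromethane (known acylation of ketene acetals; no stereocentre).

Step 4
Reactants: 9 4,4-dimethoxybut-3-en-2-one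
Product: 10 1,1-dimethoxy-3-(trimethylsilyloxy)buta-1,3-diene
Conditions: TMSOTf, Et3N, Et2O, 0 °C; decant from the salt layer, distil, use fresh
Reagents that add atoms: trimethylsilyl trifluoromethanesulfonate, C[Si](C)(C)OS(=O)(=O)C(F)(F)F
Why: Amine-mediated enolisation and O-silylation of the methyl ketone (silyl enol ether formation) can only occur at the methyl group, the sole enolisable position, so the 2-silyloxy diene is the only product to be expected.

Step 5
Reactants: 6 (1α,2α,3β,4β)-1,1'-(2,4-diphenylcyclobutane-1,3-diyl)bis(prop-2-yn-1-one); 10 1,1-dimethoxy-3-(trimethylsilyloxy)buta-1,3-diene (two equivalents react)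
Product: 13 (1α,2α,3β,4β)-(2,4-diphenylcyclobutane-1,3-diyl)bis[(4-hydroxy-2-methoxyphenyl)methanone], via bis(cyclohexa-1,4-diene) cycloadduct 11 (not isolated), via bis(aryl trimethylsilyl ether) 12 (not isolated)
Conditions: 10 (4 equiv), toluene, 20 → 60 °C; then 0.1 M HCl, THF, 0 °C, 15 min
Reagents that add atoms: none
Why: Each ynone is an electron-poor dienophile and 10 an electron-rich diene, so two normal-demand, asynchronous concerted [4+2] cycloadditions (Diels–Alder) should take place, the diene CH2 terminus bonding to the ynone β-carbon (C5′–C6′) and the ketene acetal carbon to the α-carbon (C1′–C2′). The closest known reaction type is the cycloaddition of 1,1-dialkoxy-3-silyloxybutadienes with acetylenic ketones and esters, whose adducts lose alcohol to give resorcinol monoethers. Each six-membered ring is closed by intermolecular [4+2] annulation of a four-carbon and a two-carbon unit, and the resulting cyclohexa-1,4-diene 11 aromatises by 1,4-elimination of methanol across C2′ and C5′ to 12, whose silyl ethers are hydrolysed in the mild acidic work-up. No stereocentre is formed, since every carbon of the new rings ends up sp2. The step needs 2,4- and not 2,6-oxygenation, which the polarisation of both partners secures (largest HOMO coefficient at the unsubstituted diene terminus, largest LUMO coefficient at the terminal alkyne carbon), and it needs both ynones to react, which the excess of diene and the independent, non-conjugated placement of the two dienophiles should secure. The cyclobutane carbons next to the ketones should keep their configuration because no base is present and the acid contact is brief and cold.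

Step 6
Reactants: 13 (1α,2α,3β,4β)-(2,4-diphenylcyclobutane-1,3-diyl)bis[(4-hydroxy-2-methoxyphenyl)methanone]
Product: 15 (1α,2α,3β,4β)-(2,4-diphenylcyclobutane-1,3-diyl)bis[(2,4-dihydroxyphenyl)methanone] (target CNP0398987.2), via tetrakis(boron aryloxide) chelate 14 (not isolated)
Conditions: BCl3 (6 equiv), CH2Cl2, −78 → 0 °C; then H2O, 0 °C
Reagents that add atoms: boron trichloride, ClB(Cl)Cl (boron and chlorine of 14 only)
Why: In this chelation-directed Lewis acid cleavage of aryl methyl ethers BCl3 binds the ketone oxygen and the ortho methoxy oxygen in a six-membered chelate, chloride removes the methyl group, and hydrolysis of the aryl borates releases the four phenols, with no stereocentre involved.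

Compound list
1 | α-truxillic acid, (1α,2α,3β,4β)-2,4-diphenylcyclobutane-1,3-dicarboxylic acid | OC(=O)[C@H]1[C@H](c2ccccc2)[C@H](C(O)=O)[C@H]1c1ccccc1 | starting material
2 | α-truxilloyl dichloride, (1α,2α,3β,4β)-2,4-diphenylcyclobutane-1,3-dicarbonyl dichloride (formed in the flask) | O=C(Cl)[C@H]1[C@H](c2ccccc2)[C@H](C(=O)Cl)[C@H]1c1ccccc1 | intermediate
3 | (1α,2α,3β,4β)-N,N'-dimethoxy-N,N'-dimethyl-2,4-diphenylcyclobutane-1,3-dicarboxamide | CON(C)C(=O)[C@H]1[C@H](c2ccccc2)[C@H](C(=O)N(C)OC)[C@H]1c1ccccc1 | intermediate
4 | ethynylmagnesium bromide | C#C[Mg]Br | starting material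
5 | bis(bromomagnesium hemiaminal) chelate: the (1α,2α,3β,4β)-2,4-diphenylcyclobutane carrying at C1 and C3 a 1-(bromomagnesiooxy)-1-[methoxy(methyl)amino]prop-2-yn-1-yl group, hemiaminal carbons of either configuration (formed in the flask) | C#CC(O[Mg]Br)(N(C)OC)[C@H]1[C@H](c2ccccc2)[C@H](C(O[Mg]Br)(N(C)OC)C#C)[C@H]1c1ccccc1 | intermediate
6 | (1α,2α,3β,4β)-1,1'-(2,4-diphenylcyclobutane-1,3-diyl)bis(prop-2-yn-1-one) | C#CC(=O)[C@H]1[C@H](c2ccccc2)[C@H](C(=O)C#C)[C@H]1c1ccccc1 | intermediate
7 | 1,1-dimethoxyethene | C=C(OC)OC | starting material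
8 | acetyl chloride | CC(=O)Cl | starting material
9 | 4,4-dimethoxybut-3-en-2-one | CC(=O)C=C(OC)OC | intermediate
10 | 1,1-dimethoxy-3-(trimethylsilyloxy)buta-1,3-diene | C=C(O[Si](C)(C)C)C=C(OC)OC | intermediate
11 | (1α,2α,3β,4β)-(2,4-diphenylcyclobutane-1,3-diyl)bis{[6,6-dimethoxy-4-(trimethylsilyloxy)cyclohexa-1,4-dien-1-yl]methanone} (formed in the flask) | O=C(C1=CCC(O[Si](C)(C)C)=CC1(OC)OC)[C@H]1[C@H](c2ccccc2)[C@H](C(=O)C2=CCC(O[Si](C)(C)C)=CC2(OC)OC)[C@H]1c1ccccc1 | intermediate
12 | (1α,2α,3β,4β)-(2,4-diphenylcyclobutane-1,3-diyl)bis{[2-methoxy-4-(trimethylsilyloxy)phenyl]methanone} (formed in the flask) | O=C(c1ccc(O[Si](C)(C)C)cc1OC)[C@H]1[C@H](c2ccccc2)[C@H](C(=O)c2ccc(O[Si](C)(C)C)cc2OC)[C@H]1c1ccccc1 | intermediate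
13 | (1α,2α,3β,4β)-(2,4-diphenylcyclobutane-1,3-diyl)bis[(4-hydroxy-2-methoxyphenyl)methanone] | O=C(c1ccc(O)cc1OC)[C@H]1[C@H](c2ccccc2)[C@H](C(=O)c2ccc(O)cc2OC)[C@H]1c1ccccc1 | intermediate
14 | tetrakis(boron aryloxide) chelate of 15: each aryl ketone closed to a six-membered ring through a BCl2 group bridging the carbonyl oxygen and the C2′ oxygen, each C4′ oxygen carrying a BCl2 group (formed in the flask) | Cl[B-]1(Cl)Oc2cc(OB(Cl)Cl)ccc2C(=[O+]1)[C@H]1[C@H](c2ccccc2)[C@H](C2=[O+][B-](Cl)(Cl)Oc3cc(OB(Cl)Cl)ccc23)[C@H]1c1ccccc1 | intermediate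
15 | (1α,2α,3β,4β)-(2,4-diphenylcyclobutane-1,3-diyl)bis[(2,4-dihydroxyphenyl)methanone], CNP0398987.2 | O=C(c1ccc(O)cc1O)[C@H]1[C@H](c2ccccc2)[C@H](C(=O)c2ccc(O)cc2O)[C@H]1c1ccccc1 | target

Total step count: 6. Longest linear sequence: 4 steps (1 → 3 → 6 → 13 → 15; the diene branch 7 → 9 → 10 → 13 → 15 is equally long).

Steps most likely to fail

Step 5. The diene may add to the ynone in an open-chain conjugate fashion without closing the ring, only one of the two ynones may react, or the diene may be lost by hydrolysis or oligomerisation before it is consumed. The fallback brings in the arene rings preformed. It sets out from 3: addition of purchased 2,4-dimethoxyphenylmagnesium bromide (THF, 0 °C → rt, Weinreb ketone synthesis) would give (1α,2α,3β,4β)-(2,4-diphenylcyclobutane-1,3-diyl)bis[(2,4-dimethoxyphenyl)methanone] F1. Cleavage of all four methyl ethers with BBr3 (CH2Cl2, −78 → 20 °C) then comes back to the route at 15.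

Step 2. The liberated N,O-dimethylhydroxylamine may add in conjugate fashion to the newly formed ynone during the quench, or addition to the second, hindered amide may stall. The fallback sets out from 2, obtained free of SOCl2 by evaporation as in step 1. Stille acylation with tributyl[(trimethylsilyl)ethynyl]stannane and catalytic PdCl2(PPh3)2 (1,2-dichloroethane, 60 °C) would give (1α,2α,3β,4β)-1,1'-(2,4-diphenylcyclobutane-1,3-diyl)bis[3-(trimethylsilyl)prop-2-yn-1-one] F2 under neutral conditions, with no amine present. Desilylation with Na2B4O7 in aqueous methanol at 20 °C comes back to the route at 6.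

Step 6. The Lewis acid may epimerise or heterolytically open the cyclobutane, each ring bond of which links a ketone-bearing and a phenyl-bearing carbon, or ether cleavage may stop halfway. The fallback removes the need for any ether cleavage and sets out from 6. The cycloaddition is run instead with 1-methoxy-1,3-bis(trimethylsilyloxy)buta-1,3-diene F3, prepared from purchased methyl 3-(trimethylsilyloxy)but-2-enoate by γ-deprotonation with LDA and O-silylation with TMSCl (THF, −78 °C). In toluene at 20 → 60 °C this would give (1α,2α,3β,4β)-(2,4-diphenylcyclobutane-1,3-diyl)bis{[6-methoxy-4,6-bis(trimethylsilyloxy)cyclohexa-1,4-dien-1-yl]methanone} F4. Dilute HCl in THF at 0 °C hydrolyses its silyl enol ethers and mixed methyl silyl ketals to the keto tautomers of the resorcinol rings, which comes back to the route directly at 15. This diene is kept in reserve because it is the stronger carbon nucleophile and more prone to open-chain addition than 10.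

Further compounds
F1 | step 5 | (1α,2α,3β,4β)-(2,4-diphenylcyclobutane-1,3-diyl)bis[(2,4-dimethoxyphenyl)methanone] | O=C(c1ccc(OC)cc1OC)[C@H]1[C@H](c2ccccc2)[C@H](C(=O)c2ccc(OC)cc2OC)[C@H]1c1ccccc1
F2 | step 2 | (1α,2α,3β,4β)-1,1'-(2,4-diphenylcyclobutane-1,3-diyl)bis[3-(trimethylsilyl)prop-2-yn-1-one] | C[Si](C)(C)C#CC(=O)[C@H]1[C@H](c2ccccc2)[C@H](C(=O)C#C[Si](C)(C)C)[C@H]1c1ccccc1
F3 | step 6 | 1-methoxy-1,3-bis(trimethylsilyloxy)buta-1,3-diene (ketene acetal geometry immaterial) | C=C(O[Si](C)(C)C)C=C(OC)O[Si](C)(C)C
F4 | step 6 | (1α,2α,3β,4β)-(2,4-diphenylcyclobutane-1,3-diyl)bis{[6-methoxy-4,6-bis(trimethylsilyloxy)cyclohexa-1,4-dien-1-yl]methanone} (ketal carbons of either configuration) | O=C(C1=CCC(O[Si](C)(C)C)=CC1(OC)O[Si](C)(C)C)[C@H]1[C@H](c2ccccc2)[C@H](C(=O)C2=CCC(O[Si](C)(C)C)=CC2(OC)O[Si](C)(C)C)[C@H]1c1ccccc1
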